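The ten-membered carbocycle (C1–C10) is disconnected at C8–C9. The C8 carbinol, the adjacent C9 oxygen and the C1=C10 alkene bearing C14 form a syn homoallylic diol monoether, the product pattern of a γ-alkoxyallylboron reagent. An aldehyde at C8 of a preformed trans-γ-lactone (C6, C7, C11, C12, lactone oxygen) is therefore tethered, through C2–C6 with the cis C4=C5 alkene, to an enantioenriched allylic pinacol boronate (boron on C1, PMB enol ether at C9, oxygen cis to C1). One thermal allyl transfer should form C8–C9, close the ring, set C8 and C9, move the alkene to C1=C10 and trade the C1 stereocentre for both new ones.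

Key step: step 19

Remark (descriptors): the enol ether needed for the syn outcome has the PMB-oxygen cis to C1 across C9=C10 ("Z-type" in allylboration usage); its CIP descriptor is E because CH2OTBS on C10 outranks C1. The C7 descriptor also switches between intermediates through priority changes only, so C7 is described as "H7 trans to H6". The cyclisation substrate 36 and its product 38 are used with 1R, 6R and 8S,9S; they were checked against the target (6R,7S,8S,9S; both ring alkenes ring-cis) and need no structural correction.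

Remark (order of events): the C1 boronate is made before the lactone, because α-lithiation of the carbamate tolerates neither lactone, imide nor free hydroxyl. Once allylboronate and enol ether are present, only neutral or mildly basic operations are used; acid and fluoride appear only after ring closure. Aldehyde 36 keeps the pinacol ester (uncatalysed, it favours the chair with C2 axial) and is cyclised as soon as it is made, since it is a β-acyloxy aldehyde.

Abbreviations: TBDPS = tert-butyldiphenylsilyl, TBS = tert-butyldimethylsilyl, TES = triethylsilyl, TMS = trimethylsilyl, PMB = 4-methoxybenzyl, Bpin = 4,4,5,5-tetramethyl-1,3,2-dioxaborolan-2-yl, Cb = N,N-diisopropylcarbamoyl. Locants C1–C15 are germacrane locants.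

**Chain C1–C6**

Step 1
Reactants: 1 propargyl alcohol
Product: 2 tert-butyl(diphenyl)(prop-2-yn-1-yloxy)silane
Conditions: TBDPSCl, imidazole, CH2Cl2, 0 °C → rt
Reagents that add atoms: tert-butyl(chloro)diphenylsilane, CC(C)(C)[Si](Cl)(c1ccccc1)c1ccccc1
Why: Routine silylation of a primary alcohol installs the C15 silyl ether, which should survive every step up to the last.

Step 2
Reactants: 2 tert-butyl(diphenyl)(prop-2-yn-1-yloxy)silane; 3 methyl chloroformate
Product: 5 methyl 4-[(tert-butyldiphenylsilyl)oxy]but-2-ynoate, via lithium acetylide 4 (not isolated)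
Conditions: nBuLi, THF, −78 °C; then 3, −78 → 0 °C
Reagents that add atoms: none
Why: Acylation of a lithium acetylide with a chloroformate is a standard route to 2-alkynoates and brings in C6.

Step 3
Reactants: 5 methyl 4-[(tert-butyldiphenylsilyl)oxy]but-2-ynoate
Product: 6 methyl (Z)-4-[(tert-butyldiphenylsilyl)oxy]-3-iodobut-2-enoate (iodine cis to the ester)
Conditions: NaI, AcOH, 60 °C
Reagents that add atoms: sodium iodide, [Na+].[I-]
Why: Conjugate anti-hydroiodination of a 2-alkynoate should give the (Z)-β-iodo enoate, which fixes the later C4=C5 geometry because the group that replaces iodine ends cis to C6.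

Step 4
Reactants: 7 allyl alcohol
Product: 9 prop-2-en-1-yl N,N-diisopropylcarbamate, via sodium alkoxide 8 (not isolated)
Conditions: NaH, THF, 0 °C; iPr2NCOCl, reflux
Reagents that add atoms: N,N-diisopropylcarbamoyl chloride, CC(C)N(C(C)C)C(Cl)=O
Why: O-Carbamoylation of the alkoxide gives the hindered carbamate that later directs α-lithiation at C1.

Step 5
Reactants: 9 prop-2-en-1-yl N,N-diisopropylcarbamate; 6 methyl (Z)-4-[(tert-butyldiphenylsilyl)oxy]-3-iodobut-2-enoate
Product: 11 methyl (E)-3-{[(tert-butyldiphenylsilyl)oxy]methyl}-6-[(diisopropylcarbamoyl)oxy]hex-2-enoate (ester cis to the C3 chain), via alkylborane 10 (not isolated)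
Conditions: 9-BBN, THF, 0 °C → rt; then 6, PdCl2(dppf), AsPh3, Cs2CO3, DMF/H2O, rt
Reagents that add atoms: none
Why: Anti-Markovnikov hydroboration and B-alkyl Suzuki–Miyaura coupling with the vinyl iodide proceed with retention of alkene geometry, so C3 should end cis to C6.

Step 6
Reactants: 11 methyl (E)-3-{[(tert-butyldiphenylsilyl)oxy]methyl}-6-[(diisopropylcarbamoyl)oxy]hex-2-enoate
Product: 12 (E)-4-{[(tert-butyldiphenylsilyl)oxy]methyl}-6-hydroxyhex-4-en-1-yl N,N-diisopropylcarbamate
Conditions: iBu2AlH, CH2Cl2, −78 °C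
Reagents that add atoms: none
Why: 1,2-Reduction of the enoate by the aluminium hydride gives the allylic alcohol (C6), the hindered carbamate being inert at −78 °C.

Step 7
Reactants: 12 (E)-4-{[(tert-butyldiphenylsilyl)oxy]methyl}-6-hydroxyhex-4-en-1-yl N,N-diisopropylcarbamate
Product: 13 (E)-4-{[(tert-butyldiphenylsilyl)oxy]methyl}-6-[(trimethylsilyl)oxy]hex-4-en-1-yl N,N-diisopropylcarbamate
Conditions: TMSCl, Et3N, CH2Cl2, 0 °C
Reagents that add atoms: chlorotrimethylsilane, C[Si](C)(C)Cl
Why: Silylation removes the only acidic proton before the lithiation, and the TMS ether can later be cleaved by K2CO3/MeOH, which neither an allylboronate nor an enol ether should feel.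

**Alkenyl boronate (C9, C10, C14)**

Step 8
Reactants: 14 4-methoxybenzyl alcohol; 15 methyl propiolate
Product: 16 methyl (E)-3-[(4-methoxybenzyl)oxy]prop-2-enoate
Conditions: DABCO (10 mol %), CH2Cl2, rt
Reagents that add atoms: none
Why: Amine-catalysed oxa-Michael addition of an alcohol to a propiolate gives the (E)-β-alkoxyacrylate.

Step 9
Reactants: 16 methyl (E)-3-[(4-methoxybenzyl)oxy]prop-2-enoate
Product: 18 methyl (Z)-2-iodo-3-[(4-methoxybenzyl)oxy]prop-2-enoate (iodine cis to the ether oxygen), via acetoxy iodide 17 (not isolated)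
Conditions: NIS, AcOH, CH2Cl2, rt; then Et3N, rt
Reagents that add atoms: N-iodosuccinimide, O=C1CCC(=O)N1I
Why: Iodo-acetoxylation of the electron-rich enol ether followed by base-induced loss of acetic acid (addition–elimination) should return the push–pull alkene as its stable isomer, with the ester trans to the ether oxygen.

Step 10
Reactants: 18 methyl (Z)-2-iodo-3-[(4-methoxybenzyl)oxy]prop-2-enoate
Product: 19 (Z)-2-iodo-3-[(4-methoxybenzyl)oxy]prop-2-en-1-ol
Conditions: iBu2AlH, CH2Cl2, −78 °C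
Reagents that add atoms: none
Why: Ester reduction by the aluminium hydride gives the primary allylic alcohol (C14) without touching the vinyl iodide or the enol ether geometry.

Step 11
Reactants: 19 (Z)-2-iodo-3-[(4-methoxybenzyl)oxy]prop-2-en-1-ol
Product: 20 tert-butyl{[(Z)-2-iodo-3-[(4-methoxybenzyl)oxy]prop-2-en-1-yl]oxy}dimethylsilane
Conditions: TBSCl, imidazole, DMF, 0 °C
Reagents that add atoms: tert-butyl(chloro)dimethylsilane, CC(C)(C)[Si](C)(C)Cl
Why: Standard silylation protects C14–OH as the TBS ether under basic conditions that the acid-sensitive alkoxy allylic alcohol tolerates.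

Step 12
Reactants: 20 tert-butyl{[(Z)-2-iodo-3-[(4-methoxybenzyl)oxy]prop-2-en-1-yl]oxy}dimethylsilane
Product: 21 tert-butyl{[(E)-3-[(4-methoxybenzyl)oxy]-2-(4,4,5,5-tetramethyl-1,3,2-dioxaborolan-2-yl)prop-2-en-1-yl]oxy}dimethylsilane (boron cis to the PMB-oxygen)
Conditions: B2pin2, PdCl2(PPh3)2 (3 mol %), PPh3, KOPh, toluene, 50 °C
Reagents that add atoms: bis(pinacolato)diboron, CC1(C)OB(OC1(C)C)B1OC(C)(C)C(C)(C)O1
Why: Miyaura borylation of an alkenyl iodide occurs with retention, so boron on C10 should stay cis to the C9 oxygen.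

**Union, lactone and aldehyde**

Step 13
Reactants: 13 (E)-4-{[(tert-butyldiphenylsilyl)oxy]methyl}-6-[(trimethylsilyl)oxy]hex-4-en-1-yl N,N-diisopropylcarbamate; 21 alkenyl boronate
Product: 25 (1R)-C1 allylic boronate alcohol HOCH2(C6)–C5H=C4(CH2OTBDPS)–C3H2–C2H2–C1H(Bpin)–C10(CH2OTBS)=C9H–OPMB (C6 cis to C3; O9 cis to C1), via lithiated carbamate 22 (not isolated), via lithium boronate complex 23 (not isolated), via trimethylsilyl ether 24 (not isolated)
Conditions: sBuLi, (−)-sparteine, Et2O, −78 °C, 5 h; 21, −78 → 35 °C; then K2CO3, MeOH, 0 °C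
Reagents that add atoms: none
Why: In this lithiation–borylation the sparteine-mediated Hoppe deprotonation removes the pro-S hydrogen at C1, borylation occurs with retention and the alkenyl group shifts from boron to carbon with inversion, which should give the (R)-C1 boronate with the alkenyl geometry intact.

Step 14
Reactants: 25 C1 allylic boronate alcohol
Product: 26 enal OHC(C6)–C5H=C4(CH2OTBDPS)–C3H2–C2H2–C1H(Bpin)–C10(CH2OTBS)=C9H–OPMB (1R)
Conditions: MnO2, CH2Cl2, rt
Reagents that add atoms: none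
Why: MnO2 oxidises the allylic alcohol under neutral conditions, and a chair-type allyl transfer from C1–B to this C6 aldehyde is strained (eight-membered ring, three-bond tether) so the enal should survive until it is used at once.

Step 15
Reactants: 27 (S)-4-benzyloxazolidin-2-one; 28 methyl 4-chloro-4-oxobutanoate
Product: 30 (S)-4-benzyl-3-(4-methoxy-4-oxobutanoyl)oxazolidin-2-one, via lithium oxazolidinide 29 (not isolated)
Conditions: nBuLi, THF, −78 °C; then 28, −78 → 0 °C
Reagents that add atoms: none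
Why: N-Acylation of the lithiated auxiliary with the acid chloride is the standard preparation of Evans imides.

Step 16
Reactants: 30 (S)-4-benzyl-3-(4-methoxy-4-oxobutanoyl)oxazolidin-2-one; 26 enal
Product: 34 trans-lactone imide (6R,7S; C8 is the imide carbonyl; H7 trans to H6), via boron enolate 31 (not isolated), via boron aldolate 32 (not isolated), via hydroxy ester 33 (not isolated)
Conditions: 30 (1.5 equiv), Bu2BOTf (1.4 equiv), iPr2NEt, CH2Cl2, 0 °C; 26, −78 → 0 °C; pH 7 buffer, MeOH; then 2-hydroxypyridine (20 mol %), toluene, 45 °C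
Reagents that add atoms: none
Why: The Evans syn-aldol of the (Z)-dibutylboron enolate through a Zimmerman–Traxler chair, steered by the (S)-benzyl auxiliary, should set C7 (S) and C6 (R), and the syn γ-hydroxy ester then closes to the trans-lactone with loss of methanol under neutral bifunctional catalysis.

Step 17
Reactants: 34 trans-lactone imide
Product: 35 hydroxymethyl lactone (C8 = CH2OH; 6R; H7 trans to H6; 1R boronate)
Conditions: NaBH4, THF/H2O, 0 °C → rt
Reagents that add atoms: none
Why: Borohydride in wet THF reduces the activated exocyclic imide carbonyl to the primary alcohol and releases the auxiliary (reductive auxiliary removal), while the γ-lactone and the C–B bond should be untouched.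

Step 18
Reactants: 35 hydroxymethyl lactone
Product: 36 lactone aldehyde with C1 allylboronate (1R,6R,7S; cyclisation substrate)
Conditions: Dess–Martin periodinane, NaHCO3, CH2Cl2, 0 °C; filtered through Florisil and used at once
Reagents that add atoms: none
Why: Buffered Dess–Martin oxidation gives the aldehyde without acid or amine base, so allylboronate, enol ether and the epimerisable β-acyloxy centre C7 should stay intact.

Step 19
Reactants: 36 lactone aldehyde with C1 allylboronate
Product: 38 ten-membered lactone with free C8 hydroxyl and C9 PMB ether (6R,8S,9S; H7 trans to H6; ring-cis C1=C10 and C4=C5), via borate ester 37 (not isolated)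
Conditions: toluene (0.002 M), 60 °C; then pH 7 phosphate buffer, rt
Reagents that add atoms: none
Why: Proposed new method: boron of the pinacol ester binds the C8 carbonyl oxygen and the allyl group is transferred through a six-membered chair (B, O, C8, C9, C10, C1) in which C9 attacks C8 while the C1–B bond breaks and the π-bond moves to C1=C10, the closest known reactions being intermolecular additions of α-substituted pinacol allylboronates and of (Z)-γ-alkoxyallylboronates to aldehydes and medium-ring closures by intramolecular allylmetal–aldehyde addition. The ten-membered ring closes by intramolecular carbonyl allylation (SE2′ allyl transfer, new bond C8–C9 endocyclic) because the tether C2–C6 joins C1 and C7, which occupy 1,4-positions of the chair. C9 (S) should follow from the enol ether geometry (oxygen cis to C1, hence axial, hence syn to O8), C8 (S) from the equatorial C7 branch on the chair whose sense is fixed by the (R)-C1–B centre, and the ring-cis C1=C10 alkene from C2 standing axial on C1. The step needs this chair (C2 axial, C7 equatorial) rather than the one with C2 equatorial and C7 axial, which would give the C9 epimer with a ring-trans alkene; it should be secured by the pinacol ester under purely thermal conditions (no Lewis acid, which favours equatorial C2), by A(1,2) strain between an equatorial C2 and CH2OTBS on C10, and by the short tether with the cis C4=C5 alkene, which cannot span two equatorial positions. The aldehyde face is set by the tether and not by Felkin–Anh induction (which would place C6 anti to C9), the main strain being the passage of C6 past the axial C9–O bond, and high dilution should suppress intermolecular allyl transfer. Hydrolysis of borate 37 on work-up frees the C8 hydroxyl while O9 stays as the PMB ether.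

**From the ring to the target**

Step 20
Reactants: 38 ten-membered lactone with free C8 hydroxyl
Product: 39 C8 triethylsilyl ether of 38
Conditions: TESOTf, 2,6-lutidine, CH2Cl2, −78 °C
Reagents that add atoms: triethylsilyl trifluoromethanesulfonate, CC[Si](CC)(CC)OS(=O)(=O)C(F)(F)F
Why: Silylation of the hindered secondary alcohol with a silyl triflate should block alkoxide-induced translactonisation to the 8,12-olide during the enolate chemistry that follows.

Step 21
Reactants: 39 C8 triethylsilyl ether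
Product: 41 C11 dimethylaminomethyl lactone (Mannich base; C11 configuration inconsequential), via lithium enolate 40 (not isolated)
Conditions: LDA, THF, −78 °C; CH2=NMe2+ I−, −78 °C → rt
Reagents that add atoms: dimethylmethyleneammonium iodide (Eschenmoser's salt), C=[N+](C)C.[I-]
Why: The lithium enolate of the γ-lactone is aminomethylated at C11 by the iminium salt (Mannich reaction), C7 carrying no β-leaving group and the new C11 centre being destroyed in the next step.

Step 22
Reactants: 41 Mannich base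
Product: 43 α-methylene lactone (C11=C13; C8–OTES, C9–OPMB, C14–OTBS, C15–OTBDPS), via ammonium iodide 42 (not isolated)
Conditions: MeI, MeOH, rt; then NaHCO3, CH2Cl2/H2O, rt
Reagents that add atoms: none
Why: Quaternisation and E1cB loss of trimethylamine (Hofmann-type elimination) should unveil the exocyclic methylene without moving it into the ring.

Step 23
Reactants: 43 α-methylene lactone
Product: 44 C8 alcohol (C14–OTBS and C15–OTBDPS retained)
Conditions: PPTS, MeOH/CH2Cl2, 0 °C
Reagents that add atoms: none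
Why: Mild acid-catalysed methanolysis cleaves the triethylsilyl ether much faster than the primary TBS and TBDPS ethers, and freeing C8 before C14 avoids a C8–O/C14 lactol at the enal stage.

Step 24
Reactants: 44 C8 alcohol
Product: 45 C8 methacrylate
Conditions: methacrylic anhydride, Et3N, DMAP, CH2Cl2, 0 °C → rt
Reagents that add atoms: methacrylic anhydride, C=C(C)C(=O)OC(=O)C(C)=C
Why: DMAP-catalysed acyl transfer esterifies the C8 alcohol while C9 is still a PMB ether, so no acyl migration is possible.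

Step 25
Reactants: 45 C8 methacrylate
Product: 46 C14 allylic alcohol
Conditions: camphorsulfonic acid (10 mol %), MeOH/CH2Cl2, 0 °C
Reagents that add atoms: none
Why: Acid-catalysed methanolysis removes the primary allylic TBS ether while the far more acid-stable primary TBDPS ether, the PMB ether and the esters should remain.

Step 26
Reactants: 46 C14 allylic alcohol
Product: 47 C14 enal (C1=C10–CHO; C2 trans to the formyl group)
Conditions: MnO2, CH2Cl2, rt
Reagents that add atoms: none
Why: MnO2 oxidises the allylic primary alcohol to the enal under neutral conditions, and the ring holds the alkene geometry.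

Step 27
Reactants: 47 C14 enal
Product: 48 C9 alcohol
Conditions: DDQ, CH2Cl2/pH 7 buffer, 0 °C
Reagents that add atoms: none
Why: Oxidative PMB cleavage by DDQ (benzylic hydride abstraction, then hydrolysis) is selective over silyl ether, esters and enal under buffered conditions.

Step 28
Reactants: 48 C9 alcohol
Product: 49 C9 acetate (C15–OTBDPS)
Conditions: Ac2O, pyridine, DMAP (cat.), CH2Cl2, 0 °C
Reagents that add atoms: acetic anhydride, CC(=O)OC(C)=O
Why: Fast DMAP-catalysed acetylation of the allylic alcohol should outrun 1,2-migration of the neighbouring methacrylate.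

Step 29
Reactants: 49 C9 acetate
Product: 50 CNP0147326.4 (6R,7S,8S,9S)
Conditions: HF·pyridine, pyridine, THF, 0 °C → rt
Reagents that add atoms: none
Why: Buffered fluoride-driven Si–O cleavage removes the last silyl ether under mildly acidic conditions that should spare the allylic acetate, the methacrylate, the enal and the α-methylene lactone.

**Compound list**

1 | propargyl alcohol | C#CCO | starting material
2 | tert-butyl(diphenyl)(prop-2-yn-1-yloxy)silane | C#CCO[Si](c1ccccc1)(c1ccccc1)C(C)(C)C | intermediate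
3 | methyl chloroformate | COC(=O)Cl | starting material
4 | lithium acetylide of 2 (not isolated) | [Li]C#CCO[Si](c1ccccc1)(c1ccccc1)C(C)(C)C | intermediate
5 | methyl 4-[(tert-butyldiphenylsilyl)oxy]but-2-ynoate | COC(=O)C#CCO[Si](c1ccccc1)(c1ccccc1)C(C)(C)C | intermediate
6 | methyl (Z)-4-[(tert-butyldiphenylsilyl)oxy]-3-iodobut-2-enoate | COC(=O)/C=C(\I)CO[Si](c1ccccc1)(c1ccccc1)C(C)(C)C | intermediate
7 | allyl alcohol | C=CCO | starting material
8 | sodium prop-2-en-1-olate (not isolated) | [Na+].[O-]CC=C | intermediate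
9 | prop-2-en-1-yl N,N-diisopropylcarbamate | C=CCOC(=O)N(C(C)C)C(C)C | intermediate
10 | 3-(9-borabicyclo[3.3.1]nonan-9-yl)propyl N,N-diisopropylcarbamate (not isolated) | CC(C)N(C(C)C)C(=O)OCCCB1C2CCCC1CCC2 | intermediate
11 | methyl (E)-3-{[(tert-butyldiphenylsilyl)oxy]methyl}-6-[(diisopropylcarbamoyl)oxy]hex-2-enoate | COC(=O)/C=C(\CCCOC(=O)N(C(C)C)C(C)C)CO[Si](c1ccccc1)(c1ccccc1)C(C)(C)C | intermediate
12 | (E)-4-{[(tert-butyldiphenylsilyl)oxy]methyl}-6-hydroxyhex-4-en-1-yl N,N-diisopropylcarbamate | OC/C=C(\CCCOC(=O)N(C(C)C)C(C)C)CO[Si](c1ccccc1)(c1ccccc1)C(C)(C)C | intermediate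
13 | (E)-4-{[(tert-butyldiphenylsilyl)oxy]methyl}-6-[(trimethylsilyl)oxy]hex-4-en-1-yl N,N-diisopropylcarbamate | C[Si](C)(C)OC/C=C(\CCCOC(=O)N(C(C)C)C(C)C)CO[Si](c1ccccc1)(c1ccccc1)C(C)(C)C | intermediate
14 | 4-methoxybenzyl alcohol | COc1ccc(CO)cc1 | starting material
15 | methyl propiolate | C#CC(=O)OC | starting material
16 | methyl (E)-3-[(4-methoxybenzyl)oxy]prop-2-enoate | COC(=O)/C=C/OCc1ccc(OC)cc1 | intermediate
17 | methyl 3-acetoxy-2-iodo-3-[(4-methoxybenzyl)oxy]propanoate (diastereomers, not isolated) | COC(=O)C(I)C(OC(C)=O)OCc1ccc(OC)cc1 | intermediate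
18 | methyl (Z)-2-iodo-3-[(4-methoxybenzyl)oxy]prop-2-enoate | COC(=O)/C(I)=C/OCc1ccc(OC)cc1 | intermediate
19 | (Z)-2-iodo-3-[(4-methoxybenzyl)oxy]prop-2-en-1-ol | OC/C(I)=C/OCc1ccc(OC)cc1 | intermediate
20 | tert-butyl{[(Z)-2-iodo-3-[(4-methoxybenzyl)oxy]prop-2-en-1-yl]oxy}dimethylsilane | CC(C)(C)[Si](C)(C)OC/C(I)=C/OCc1ccc(OC)cc1 | intermediate
21 | tert-butyl{[(E)-3-[(4-methoxybenzyl)oxy]-2-(4,4,5,5-tetramethyl-1,3,2-dioxaborolan-2-yl)prop-2-en-1-yl]oxy}dimethylsilane (B cis to O) | CC(C)(C)[Si](C)(C)OC/C(B1OC(C)(C)C(C)(C)O1)=C/OCc1ccc(OC)cc1 | intermediate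
22 | (S)-C1-lithiated carbamate of 13 (not isolated) | CC(C)N(C(C)C)C(=O)O[C@@H]([Li])CC/C(CO[Si](c1ccccc1)(c1ccccc1)C(C)(C)C)=C\CO[Si](C)(C)C | intermediate
23 | lithium boronate complex from 22 and 21 (not isolated) | [Li+].CC(C)N(C(C)C)C(=O)O[C@H](CC/C(CO[Si](c1ccccc1)(c1ccccc1)C(C)(C)C)=C\CO[Si](C)(C)C)[B-]1(OC(C)(C)C(C)(C)O1)/C(CO[Si](C)(C)C(C)(C)C)=C\OCc1ccc(OC)cc1 | intermediate
24 | C6 trimethylsilyl ether of 25 (not isolated) | C[Si](C)(C)OC/C=C(\CC[C@@H](B1OC(C)(C)C(C)(C)O1)/C(CO[Si](C)(C)C(C)(C)C)=C\OCc1ccc(OC)cc1)CO[Si](c1ccccc1)(c1ccccc1)C(C)(C)C | intermediate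
25 | (1R)-C1 allylic boronate alcohol (C6–OH; 4E; O9 cis to C1) | OC/C=C(\CC[C@@H](B1OC(C)(C)C(C)(C)O1)/C(CO[Si](C)(C)C(C)(C)C)=C\OCc1ccc(OC)cc1)CO[Si](c1ccccc1)(c1ccccc1)C(C)(C)C | intermediate
26 | (1R)-C6 enal with C1 boronate | O=C/C=C(\CC[C@@H](B1OC(C)(C)C(C)(C)O1)/C(CO[Si](C)(C)C(C)(C)C)=C\OCc1ccc(OC)cc1)CO[Si](c1ccccc1)(c1ccccc1)C(C)(C)C | intermediate
27 | (S)-4-benzyloxazolidin-2-one | O=C1N[C@@H](Cc2ccccc2)CO1 | starting material
28 | methyl 4-chloro-4-oxobutanoate | COC(=O)CCC(Cl)=O | starting material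
29 | lithium salt of 27 (not isolated) | [Li]N1[C@@H](Cc2ccccc2)COC1=O | intermediate
30 | (S)-4-benzyl-3-(4-methoxy-4-oxobutanoyl)oxazolidin-2-one | COC(=O)CCC(=O)N1[C@@H](Cc2ccccc2)COC1=O | intermediate
31 | (Z)-dibutylboron enolate of 30 (not isolated) | COC(=O)C/C=C(\OB(CCCC)CCCC)N1[C@@H](Cc2ccccc2)COC1=O | intermediate
32 | dibutylboron aldolate (6R,7S; not isolated) | O=C(N1[C@@H](Cc2ccccc2)COC1=O)[C@@H](CC(=O)OC)[C@H](OB(CCCC)CCCC)/C=C(\CC[C@@H](B1OC(C)(C)C(C)(C)O1)/C(CO[Si](C)(C)C(C)(C)C)=C\OCc1ccc(OC)cc1)CO[Si](c1ccccc1)(c1ccccc1)C(C)(C)C | intermediate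
33 | syn-aldol hydroxy ester (6R,7S; not isolated) | O=C(N1[C@@H](Cc2ccccc2)COC1=O)[C@@H](CC(=O)OC)[C@H](O)/C=C(\CC[C@@H](B1OC(C)(C)C(C)(C)O1)/C(CO[Si](C)(C)C(C)(C)C)=C\OCc1ccc(OC)cc1)CO[Si](c1ccccc1)(c1ccccc1)C(C)(C)C | intermediate
34 | trans-lactone imide (6R,7S,1R) | O=C(N1[C@@H](Cc2ccccc2)COC1=O)[C@H]1CC(=O)O[C@@H]1/C=C(/CO[Si](c1ccccc1)(c1ccccc1)C(C)(C)C)CC[C@@H](B1OC(C)(C)C(C)(C)O1)/C(CO[Si](C)(C)C(C)(C)C)=C\OCc1ccc(OC)cc1 | intermediate
35 | hydroxymethyl trans-lactone (C8 = CH2OH) | OC[C@H]1CC(=O)O[C@@H]1/C=C(/CO[Si](c1ccccc1)(c1ccccc1)C(C)(C)C)CC[C@@H](B1OC(C)(C)C(C)(C)O1)/C(CO[Si](C)(C)C(C)(C)C)=C\OCc1ccc(OC)cc1 | intermediate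
36 | lactone aldehyde with C1 allylboronate (1R,6R,7S) | O=C[C@H]1CC(=O)O[C@@H]1/C=C(/CO[Si](c1ccccc1)(c1ccccc1)C(C)(C)C)CC[C@@H](B1OC(C)(C)C(C)(C)O1)/C(CO[Si](C)(C)C(C)(C)C)=C\OCc1ccc(OC)cc1 | intermediate
37 | C8–O–Bpin borate of 38 (not isolated) | CC1(C)OB(O[C@H]2[C@H]3CC(=O)O[C@@H]3/C=C(/CO[Si](c3ccccc3)(c3ccccc3)C(C)(C)C)CC/C=C(/CO[Si](C)(C)C(C)(C)C)[C@@H]2OCc2ccc(OC)cc2)OC1(C)C | intermediate
38 | ten-membered lactone, C8–OH, C9–OPMB (6R,8S,9S) | O[C@H]1[C@H]2CC(=O)O[C@@H]2/C=C(/CO[Si](c3ccccc3)(c3ccccc3)C(C)(C)C)CC/C=C(/CO[Si](C)(C)C(C)(C)C)[C@@H]1OCc1ccc(OC)cc1 | intermediate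
39 | C8 triethylsilyl ether of 38 | CC[Si](CC)(CC)O[C@H]1[C@H]2CC(=O)O[C@@H]2/C=C(/CO[Si](c3ccccc3)(c3ccccc3)C(C)(C)C)CC/C=C(/CO[Si](C)(C)C(C)(C)C)[C@@H]1OCc1ccc(OC)cc1 | intermediate
40 | lithium enolate of 39 (not isolated) | CC[Si](CC)(CC)O[C@H]1[C@H]2C=C(O[Li])O[C@@H]2/C=C(/CO[Si](c3ccccc3)(c3ccccc3)C(C)(C)C)CC/C=C(/CO[Si](C)(C)C(C)(C)C)[C@@H]1OCc1ccc(OC)cc1 | intermediate
41 | C11 dimethylaminomethyl lactone (C11 unassigned) | CC[Si](CC)(CC)O[C@H]1[C@H]2C(CN(C)C)C(=O)O[C@@H]2/C=C(/CO[Si](c3ccccc3)(c3ccccc3)C(C)(C)C)CC/C=C(/CO[Si](C)(C)C(C)(C)C)[C@@H]1OCc1ccc(OC)cc1 | intermediate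
42 | trimethylammonium iodide of 41 (not isolated) | CC[Si](CC)(CC)O[C@H]1[C@H]2C(C[N+](C)(C)C)C(=O)O[C@@H]2/C=C(/CO[Si](c3ccccc3)(c3ccccc3)C(C)(C)C)CC/C=C(/CO[Si](C)(C)C(C)(C)C)[C@@H]1OCc1ccc(OC)cc1.[I-] | intermediate
43 | α-methylene lactone, C8–OTES | CC[Si](CC)(CC)O[C@H]1[C@H]2C(=C)C(=O)O[C@@H]2/C=C(/CO[Si](c3ccccc3)(c3ccccc3)C(C)(C)C)CC/C=C(/CO[Si](C)(C)C(C)(C)C)[C@@H]1OCc1ccc(OC)cc1 | intermediate
44 | α-methylene lactone, C8–OH | O[C@H]1[C@H]2C(=C)C(=O)O[C@@H]2/C=C(/CO[Si](c3ccccc3)(c3ccccc3)C(C)(C)C)CC/C=C(/CO[Si](C)(C)C(C)(C)C)[C@@H]1OCc1ccc(OC)cc1 | intermediate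
45 | C8 methacrylate, C14–OTBS | C=C(C)C(=O)O[C@H]1[C@H]2C(=C)C(=O)O[C@@H]2/C=C(/CO[Si](c3ccccc3)(c3ccccc3)C(C)(C)C)CC/C=C(/CO[Si](C)(C)C(C)(C)C)[C@@H]1OCc1ccc(OC)cc1 | intermediate
46 | C8 methacrylate, C14–OH | C=C(C)C(=O)O[C@H]1[C@H]2C(=C)C(=O)O[C@@H]2/C=C(/CO[Si](c3ccccc3)(c3ccccc3)C(C)(C)C)CC/C=C(/CO)[C@@H]1OCc1ccc(OC)cc1 | intermediate
47 | C14 enal, C9–OPMB | C=C(C)C(=O)O[C@H]1[C@H]2C(=C)C(=O)O[C@@H]2/C=C(/CO[Si](c3ccccc3)(c3ccccc3)C(C)(C)C)CC/C=C(/C=O)[C@@H]1OCc1ccc(OC)cc1 | intermediate
48 | C14 enal, C9–OH | C=C(C)C(=O)O[C@H]1[C@H]2C(=C)C(=O)O[C@@H]2/C=C(/CO[Si](c3ccccc3)(c3ccccc3)C(C)(C)C)CC/C=C(/C=O)[C@@H]1O | intermediate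
49 | C9 acetate, C15–OTBDPS | C=C(C)C(=O)O[C@H]1[C@H]2C(=C)C(=O)O[C@@H]2/C=C(/CO[Si](c3ccccc3)(c3ccccc3)C(C)(C)C)CC/C=C(/C=O)[C@@H]1OC(C)=O | intermediate
50 | CNP0147326.4 (6R,7S,8S,9S) | C=C(C)C(=O)O[C@H]1[C@H]2C(=C)C(=O)O[C@@H]2/C=C(/CO)CC/C=C(/C=O)[C@@H]1OC(C)=O | target

**Count**

Total: 29 steps. Longest linear sequence: 22 steps (1, 2, 3, 5, 6, 7, 13, 14, 16–29).

**Steps most likely to fail**

1. Step 19. The ring closure may be slower than intermolecular allyl transfer (oligomers), may run through the other chair (C2 equatorial, C7 axial) to the C9 epimer with a ring-trans alkene, or may lose to β-elimination of the lactone carboxylate from the aldehyde on long heating. The fallback uses known reactions only, sets out from 6, 21 and 30, and returns at 38. Negishi coupling of 6 with but-3-enylzinc bromide (Pd(PPh3)4, THF) should give the dienoate F1; iBu2AlH gives the dienol F2 and MnO2 the dienal F3. The Evans aldol of F3 with boron enolate 31 (from 30) gives the boron aldolate F4 and on work-up the hydroxy ester F5, which lactonises to the lactone imide F6; NaBH4 gives the hydroxymethyl lactone F7 and Dess–Martin oxidation the boron-free lactone aldehyde F8. Matteson homologation of 21 with chloromethyllithium (ICH2Cl, nBuLi, −78 °C → rt) gives the allylic boronate F9, with CH2–B cis to the PMB-oxygen and no stereocentre on carbon. Intermolecular (Z)-γ-alkoxyallylboration of F8 with F9 in toluene should give the borate F10 and, after buffer, the syn diene alcohol F11 (C8–OH, C9–OPMB, 1,1-disubstituted C10=CH2); the face is chosen by C7, with H7 next to the axial C9–O bond and C6 anti. Ring-closing metathesis of F11 between C10=CH2 and the terminal vinyl group at C1 (Hoveyda–Grubbs second-generation catalyst, toluene, 0.001 M, 80 °C) then forms C1=C10 and gives 38.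

2. Step 13. Lithiation may be incomplete or may compete with deprotonation next to the allylic silyl ethers, and the lithiated carbamate may add poorly to the α-branched, electron-rich alkenyl boronate or revert before migration. The fallback builds the same boronate complex from the other side; it sets out from 13 and 20 and returns at 23 (and so at 25). The lithiated carbamate 22 is trapped with 2-isopropoxy-4,4,5,5-tetramethyl-1,3,2-dioxaborolane to give the isolable α-(carbamoyloxy)alkyl boronate F12 (1S, retention). Iodine–lithium exchange on 20 (tBuLi, Et2O, −78 °C) gives the alkenyllithium F13, which adds to the unhindered boron of F12 to form 23; warming and K2CO3/MeOH then give 25 as in step 13.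

3. Step 16. Residual boron triflate or borinic acid may attack the allyl–B bond or the enol ether, the aldolate may resist non-oxidative cleavage, and neutral lactonisation may be slow or give way to retro-aldol. The fallback changes the enolate metal and the auxiliary; it sets out from 26 and 28 and returns at 35. N-Acylation of (R)-4-benzylthiazolidine-2-thione with 28 (Et3N, DMAP) gives the acyl thiazolidinethione F14. Sn(OTf)2 and N-ethylpiperidine (CH2Cl2, −40 °C) give the divalent tin enolate F15, which should add to 26 at −78 °C through the chelated (Nagao) transition state, whose facial sense is opposite to that of the boron enolate, hence the (R)-auxiliary; a buffer work-up without oxidant gives the syn hydroxy ester F16. Lactonisation gives the lactone thioimide F17, and NaBH4 in THF/H2O cleaves the thioimide to 35.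

Further compounds
F1 | step 19 | methyl (E)-3-{[(tert-butyldiphenylsilyl)oxy]methyl}hepta-2,6-dienoate | COC(=O)/C=C(\CCC=C)CO[Si](c1ccccc1)(c1ccccc1)C(C)(C)C
F2 | step 19 | (E)-3-{[(tert-butyldiphenylsilyl)oxy]methyl}hepta-2,6-dien-1-ol | OC/C=C(\CCC=C)CO[Si](c1ccccc1)(c1ccccc1)C(C)(C)C
F3 | step 19 | (E)-3-{[(tert-butyldiphenylsilyl)oxy]methyl}hepta-2,6-dienal | O=C/C=C(\CCC=C)CO[Si](c1ccccc1)(c1ccccc1)C(C)(C)C
F4 | step 19 | dibutylboron aldolate from 31 and F3 (6R,7S) | O=C(N1[C@@H](Cc2ccccc2)COC1=O)[C@@H](CC(=O)OC)[C@H](OB(CCCC)CCCC)/C=C(\CCC=C)CO[Si](c1ccccc1)(c1ccccc1)C(C)(C)C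
F5 | step 19 | syn-aldol hydroxy ester (6R,7S) | O=C(N1[C@@H](Cc2ccccc2)COC1=O)[C@@H](CC(=O)OC)[C@H](O)/C=C(\CCC=C)CO[Si](c1ccccc1)(c1ccccc1)C(C)(C)C
F6 | step 19 | boron-free trans-lactone imide | O=C(N1[C@@H](Cc2ccccc2)COC1=O)[C@H]1CC(=O)O[C@@H]1/C=C(/CO[Si](c1ccccc1)(c1ccccc1)C(C)(C)C)CCC=C
F7 | step 19 | boron-free hydroxymethyl lactone | OC[C@H]1CC(=O)O[C@@H]1/C=C(/CO[Si](c1ccccc1)(c1ccccc1)C(C)(C)C)CCC=C
F8 | step 19 | boron-free lactone aldehyde (6R,7S) | O=C[C@H]1CC(=O)O[C@@H]1/C=C(/CO[Si](c1ccccc1)(c1ccccc1)C(C)(C)C)CCC=C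
F9 | step 19 | tert-butyl{[3-[(4-methoxybenzyl)oxy]-2-[(4,4,5,5-tetramethyl-1,3,2-dioxaborolan-2-yl)methyl]prop-2-en-1-yl]oxy}dimethylsilane (CH2B cis to O) | CC(C)(C)[Si](C)(C)OC/C(CB1OC(C)(C)C(C)(C)O1)=C/OCc1ccc(OC)cc1
F10 | step 19 | C8–O–Bpin borate of F11 | CC1(C)OB(O[C@H]([C@@H](OCc2ccc(OC)cc2)C(=C)CO[Si](C)(C)C(C)(C)C)[C@H]2CC(=O)O[C@@H]2/C=C(/CO[Si](c2ccccc2)(c2ccccc2)C(C)(C)C)CCC=C)OC1(C)C
F11 | step 19 | syn diene alcohol (6R,8S,9S; C10=CH2; vinyl at C1) | O[C@H]([C@@H](OCc1ccc(OC)cc1)C(=C)CO[Si](C)(C)C(C)(C)C)[C@H]1CC(=O)O[C@@H]1/C=C(/CO[Si](c1ccccc1)(c1ccccc1)C(C)(C)C)CCC=C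
F12 | step 13 | (1S)-α-(carbamoyloxy)alkyl pinacol boronate from 13 | C[Si](C)(C)OC/C=C(\CC[C@@H](OC(=O)N(C(C)C)C(C)C)B1OC(C)(C)C(C)(C)O1)CO[Si](c1ccccc1)(c1ccccc1)C(C)(C)C
F13 | step 13 | alkenyllithium from 20 (Li cis to O) | [Li]/C(CO[Si](C)(C)C(C)(C)C)=C\OCc1ccc(OC)cc1
F14 | step 16 | (R)-4-benzyl-3-(4-methoxy-4-oxobutanoyl)thiazolidine-2-thione | COC(=O)CCC(=O)N1[C@H](Cc2ccccc2)CSC1=S
F15 | step 16 | divalent tin (Z)-enolate of F14 | COC(=O)C/C=C(\O[Sn]OS(=O)(=O)C(F)(F)F)N1[C@H](Cc2ccccc2)CSC1=S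
F16 | step 16 | syn-aldol hydroxy ester of the thioimide (6R,7S) | O=C(N1[C@H](Cc2ccccc2)CSC1=S)[C@@H](CC(=O)OC)[C@H](O)/C=C(\CC[C@@H](B1OC(C)(C)C(C)(C)O1)/C(CO[Si](C)(C)C(C)(C)C)=C\OCc1ccc(OC)cc1)CO[Si](c1ccccc1)(c1ccccc1)C(C)(C)C
F17 | step 16 | trans-lactone thioimide | O=C(N1[C@H](Cc2ccccc2)CSC1=S)[C@H]1CC(=O)O[C@@H]1/C=C(/CO[Si](c1ccccc1)(c1ccccc1)C(C)(C)C)CC[C@@H](B1OC(C)(C)C(C)(C)O1)/C(CO[Si](C)(C)C(C)(C)C)=C\OCc1ccc(OC)cc1
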